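**Retrosynthetic overview**
- Feature: the ketone carbon C1 is bonded to the benzene carbon that lies between the two hydroxyl-bearing ring carbons (methoxy para to it). Acyl carbon and one ortho oxygen are therefore neighbours and are installed together by inserting an aryne into the C–O bond of a carboxylic acid.
- C6=C7 (Z): Wittig union of the C1–C6 keto aldehyde with the C7–C18 ylide, followed by global desilylation.
- Aryl–C1 and aryl–O bonds: 5-methoxy-3-(MOM-oxy)benzyne (from the ortho-silyl aryl triflate, made from 5-methoxyresorcinol by carbamate-directed ortho-silylation) plus hept-6-enoic acid.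
- C7–C18: C12=C13 (Z) by Wittig of the (Z)-hex-3-enyl ylide with a C7–C12 enal; C10=C11 (E) by a stabilised Wittig on (R)-2,4-bis(silyloxy)butanal.
- Rings: none is formed; the benzene ring is bought and no ring closes anywhere in the route.

Key step: step 5

Remark: C9 is R (OH > C10 > C8 > H). (R)-α-Hydroxy-γ-butyrolactone is assumed to be bought as the single enantiomer and is used as the source of C9 because it holds C10 at the acid level and C7 as the lactone alcohol.

**Route**

Step 1
Reactants: 1 5-methoxyresorcinol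
Product: 2 3-methoxy-5-(methoxymethoxy)phenol
Conditions: MOMCl (1.0 equiv), i-Pr2NEt (1.1 equiv), THF, 0 °C to rt
Reagents that add atoms: chloromethyl methyl ether, COCCl
Why: O-alkylation of one of two equivalent phenols by the α-chloro ether (Williamson type) should give the mono-ether as the main part of a statistical mixture, from which bis-ether and unreacted 1 are separated by chromatography and 1 is recycled.

Step 2
Reactants: 2 3-methoxy-5-(methoxymethoxy)phenol
Product: 3 3-methoxy-5-(methoxymethoxy)phenyl N-isopropylcarbamate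
Conditions: i-PrNCO (1.2 equiv), Et3N (0.2 equiv), CH2Cl2, rt
Reagents that add atoms: isopropyl isocyanate, CC(C)N=C=O
Why: Amine-catalysed addition of the phenol to the isocyanate gives the O-aryl carbamate, a strong director for ortho-metalation that is later removed under mild base.

Step 3
Reactants: 3 3-methoxy-5-(methoxymethoxy)phenyl N-isopropylcarbamate
Product: 7 5-methoxy-3-(methoxymethoxy)-2-(trimethylsilyl)phenyl N-isopropylcarbamate, via N-silyl carbamate 4 (not isolated), via aryllithium 5 (not isolated), via N-silyl aryl silane 6 (not isolated)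
Conditions: TBSOTf, TMEDA, Et2O, 0 °C to rt; then n-BuLi, TMEDA, −78 °C; then TMSCl, −78 °C to rt; brief cold aq. NaHSO4 work-up
Reagents that add atoms: chlorotrimethylsilane, C[Si](C)(C)Cl
Why: Directed ortho-metalation of the carbamate, N-silylated in the flask, should occur at the ring carbon flanked by the carbamate and the MOM-oxy group (the two stronger, chelating directors) rather than at the carbon between carbamate and methoxy; the aryllithium is silylated at −78 °C before a carbamoyl shift can set in, and the N–Si bond is hydrolysed on work-up.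

Step 4
Reactants: 7 5-methoxy-3-(methoxymethoxy)-2-(trimethylsilyl)phenyl N-isopropylcarbamate
Product: 9 5-methoxy-3-(methoxymethoxy)-2-(trimethylsilyl)phenyl trifluoromethanesulfonate, via silyl phenol 8 (not isolated)
Conditions: DBU, Et2NH, MeCN, 40 °C; then PhNTf2, rt
Reagents that add atoms: N-phenylbis(trifluoromethanesulfonimide), O=S(=O)(N(c1ccccc1)S(=O)(=O)C(F)(F)F)C(F)(F)F
Why: Base-induced E1cB cleavage of the N–H carbamate (the isocyanate is trapped by Et2NH as a urea) frees the ortho-silyl phenoxide, which is triflated in the same flask, so the acid-sensitive silyl phenol is never handled.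

Step 5
Reactants: 9 5-methoxy-3-(methoxymethoxy)-2-(trimethylsilyl)phenyl trifluoromethanesulfonate (1.5 equiv); 10 hept-6-enoic acid (1.0 equiv)
Product: 12 1-[2-hydroxy-4-methoxy-6-(methoxymethoxy)phenyl]hept-6-en-1-one, via aryne 11 (not isolated)
Conditions: CsF (4 equiv), THF, 125 °C, sealed tube
Reagents that add atoms: none
Why: Fluoride attacks silicon of 9 and triflate leaves, giving aryne 11 with its triple bond next to the MOM-oxy carbon; the carboxylate of 10 adds through oxygen to the aryne carbon remote from the MOM-oxy group, which places the aryl anion beside that inductively withdrawing oxygen. The anion attacks its own ester carbonyl and the four-membered alkoxide opens by C–O cleavage to the ortho-acyl phenoxide, a net insertion into the acid C–O bond that forms the aryl–O and aryl–C(=O) bonds on neighbouring carbons. The closest known reaction type is the fluoride-induced insertion of arynes into carboxylic acids to give ortho-hydroxyaryl ketones, known for aliphatic acids and for 3-alkoxy arynes. No ring is closed (the four-membered intermediate is transient) and no stereocentre is formed. The step needs regioselective addition, secured by the polarisation that the 3-MOM-oxy group imposes on the aryne (the weaker, opposite bias of the 5-methoxy group is overridden), and acyl transfer in preference to protonation of the aryl anion, favoured by hot THF, which offers no acidic C–H bond. The terminal alkene and the MOM acetal should be inert to CsF at this temperature.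

Step 6
Reactants: 12 1-[2-hydroxy-4-methoxy-6-(methoxymethoxy)phenyl]hept-6-en-1-one
Product: 13 1-(2,6-dihydroxy-4-methoxyphenyl)hept-6-en-1-one
Conditions: HCl (3 M in MeOH), MeOH, 40 °C
Reagents that add atoms: none
Why: Acid-catalysed acetal methanolysis removes the MOM group while the molecule holds only a terminal alkene and an aryl ketone, so that no acid is needed once the acid-labile dienyl carbinol is present.

Step 7
Reactants: 13 1-(2,6-dihydroxy-4-methoxyphenyl)hept-6-en-1-one
Product: 14 1-[2,6-bis(tert-butyldimethylsilyloxy)-4-methoxyphenyl]hept-6-en-1-one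
Conditions: TBSCl (3 equiv), imidazole (6 equiv), DMF, rt to 40 °C
Reagents that add atoms: tert-butyldimethylsilyl chloride, CC(C)(C)[Si](C)(C)Cl
Why: Imidazole-promoted silylation of both hydrogen-bonded phenols masks the acidic OH groups for the periodate and ylide steps and gives ethers that fluoride removes at the end together with the C9 silyl ether.

Step 8
Reactants: 14 1-[2,6-bis(tert-butyldimethylsilyloxy)-4-methoxyphenyl]hept-6-en-1-one
Product: 15 6-[2,6-bis(tert-butyldimethylsilyloxy)-4-methoxyphenyl]-6-oxohexanal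
Conditions: OsO4 (2 mol %), NaIO4 (4 equiv), 2,6-lutidine, dioxane/H2O 3:1, rt
Reagents that add atoms: osmium tetroxide, O=[Os](=O)(=O)=O (transfers the oxygen); sodium periodate, [Na+].[O-]I(=O)(=O)=O (stoichiometric oxygen source)
Why: Lemieux–Johnson cleavage (dihydroxylation, then periodate glycol cleavage) of the only alkene gives the C6 aldehyde; it is preferred to ozonolysis because the trioxygenated arene is sensitive to ozone.

Step 9
Reactants: 16 (Z)-hex-3-en-1-ol
Product: 17 (Z)-1-iodohex-3-ene
Conditions: I2, PPh3, imidazole, CH2Cl2, 0 °C to rt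
Reagents that add atoms: iodine, II
Why: Appel-type iodination displaces the primary oxyphosphonium by iodide (SN2) and leaves the Z alkene untouched.

Step 10
Reactants: 17 (Z)-1-iodohex-3-ene
Product: 18 [(Z)-hex-3-enyl]triphenylphosphonium iodide
Conditions: PPh3, MeCN, reflux
Reagents that add atoms: triphenylphosphine, c1ccc(cc1)P(c1ccccc1)c1ccccc1
Why: SN2 quaternisation of the phosphine by the primary iodide gives the Wittig salt for C13–C18.

Step 11
Reactants: 19 (R)-α-hydroxy-γ-butyrolactone
Product: 20 (R)-3-(tert-butyldimethylsilyloxy)dihydrofuran-2(3H)-one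
Conditions: TBSCl, imidazole, DMF, rt
Reagents that add atoms: tert-butyldimethylsilyl chloride, CC(C)(C)[Si](C)(C)Cl
Why: Silylation of the secondary alcohol protects the future C9 oxygen; the stereocentre, taken from the chiral pool, is not involved.

Step 12
Reactants: 20 (R)-3-(tert-butyldimethylsilyloxy)dihydrofuran-2(3H)-one
Product: 21 (R)-2-(tert-butyldimethylsilyloxy)-4-hydroxy-N-methoxy-N-methylbutanamide
Conditions: MeNH(OMe)·HCl, i-PrMgCl, THF, −20 to 0 °C; cold aq. NH4Cl quench
Reagents that add atoms: N,O-dimethylhydroxylamine hydrochloride, CNOC.Cl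
Why: Aminolysis of the lactone by the chloromagnesium amide (Weinreb amide formation) opens the ring and so tells C10 (amide) from C7 (free alcohol), at a temperature low enough that the α-silyloxy centre should not be enolised.

Step 13
Reactants: 21 (R)-2-(tert-butyldimethylsilyloxy)-4-hydroxy-N-methoxy-N-methylbutanamide
Product: 22 (R)-2,4-bis(tert-butyldimethylsilyloxy)-N-methoxy-N-methylbutanamide
Conditions: TBSCl, imidazole, CH2Cl2, 0 °C to rt, on crude 21
Reagents that add atoms: tert-butyldimethylsilyl chloride, CC(C)(C)[Si](C)(C)Cl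
Why: Prompt silylation of the primary alcohol prevents relactonisation of the γ-hydroxy amide and installs the group that is later cleaved selectively at C7.

Step 14
Reactants: 22 (R)-2,4-bis(tert-butyldimethylsilyloxy)-N-methoxy-N-methylbutanamide
Product: 23 (R)-2,4-bis(tert-butyldimethylsilyloxy)butanal
Conditions: i-Bu2AlH, THF, −78 °C; Rochelle salt work-up
Reagents that add atoms: none
Why: Hydride reduction of the Weinreb amide stops at the chelated aluminium hemiaminal, which releases the α-silyloxy aldehyde only on work-up, so neither over-reduction nor epimerisation is expected.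

Step 15
Reactants: 23 (R)-2,4-bis(tert-butyldimethylsilyloxy)butanal
Product: 24 (R,E)-4,6-bis(tert-butyldimethylsilyloxy)hex-2-enal
Conditions: Ph3P=CHCHO, toluene, 50 °C
Reagents that add atoms: (triphenylphosphoranylidene)acetaldehyde, O=CC=P(c1ccccc1)(c1ccccc1)c1ccccc1
Why: Wittig olefination by the stabilised formyl ylide gives the E enal (C10=C11) under neutral conditions that should leave the adjacent silyloxy stereocentre intact.

Step 16
Reactants: 18 [(Z)-hex-3-enyl]triphenylphosphonium iodide; 24 (R,E)-4,6-bis(tert-butyldimethylsilyloxy)hex-2-enal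
Product: 26 (3R,4E,6Z,9Z)-1,3-bis(tert-butyldimethylsilyloxy)dodeca-4,6,9-triene, via hexenylidene ylide 25 (not isolated)
Conditions: 18, NaN(SiMe3)2, THF, −78 to 0 °C; then 24, −78 °C to rt
Reagents that add atoms: none
Why: A non-stabilised, lithium-free ylide adds 1,2 to the enal in a kinetically controlled Wittig reaction and should give the Z alkene at C12=C13, the E alkene and the C9 centre of 24 being carried through unchanged.

Step 17
Reactants: 26 (3R,4E,6Z,9Z)-1,3-bis(tert-butyldimethylsilyloxy)dodeca-4,6,9-triene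
Product: 27 (3R,4E,6Z,9Z)-3-(tert-butyldimethylsilyloxy)dodeca-4,6,9-trien-1-ol
Conditions: HF·pyridine, pyridine, THF, 0 °C
Reagents that add atoms: none
Why: Buffered fluoride desilylation is sterically controlled and should cleave the primary silyl ether well before the secondary allylic one, without the acid that would ionise the dienylic position.

Step 18
Reactants: 27 (3R,4E,6Z,9Z)-3-(tert-butyldimethylsilyloxy)dodeca-4,6,9-trien-1-ol
Product: 28 (3R,4E,6Z,9Z)-3-(tert-butyldimethylsilyloxy)-1-iodododeca-4,6,9-triene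
Conditions: I2, PPh3, imidazole, CH2Cl2, 0 °C, dark
Reagents that add atoms: iodine, II
Why: Appel-type iodination of the primary alcohol under buffered, cold conditions is compatible with the triene and the allylic silyl ether.

Step 19
Reactants: 28 (3R,4E,6Z,9Z)-3-(tert-butyldimethylsilyloxy)-1-iodododeca-4,6,9-triene
Product: 29 [(3R,4E,6Z,9Z)-3-(tert-butyldimethylsilyloxy)dodeca-4,6,9-trienyl]triphenylphosphonium iodide
Conditions: PPh3, i-Pr2NEt (cat.), MeCN, 60 °C, dark
Reagents that add atoms: triphenylphosphine, c1ccc(cc1)P(c1ccccc1)c1ccccc1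
Why: SN2 quaternisation at the unhindered primary iodide gives the C7–C18 salt, whose γ-silyloxy group is too far from phosphorus to be eliminated on ylide formation.

Step 20
Reactants: 29 [(3R,4E,6Z,9Z)-3-(tert-butyldimethylsilyloxy)dodeca-4,6,9-trienyl]triphenylphosphonium iodide; 15 6-[2,6-bis(tert-butyldimethylsilyloxy)-4-methoxyphenyl]-6-oxohexanal
Product: 31 (6Z,9R,10E,12Z,15Z)-1-[2,6-bis(tert-butyldimethylsilyloxy)-4-methoxyphenyl]-9-(tert-butyldimethylsilyloxy)octadeca-6,10,12,15-tetraen-1-one, via trienylidene ylide 30 (not isolated)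
Conditions: 29 (1.2 equiv), NaN(SiMe3)2 (1.1 equiv), THF, −78 °C; then 15, −78 to 0 °C
Reagents that add atoms: none
Why: Z-selective Wittig olefination of the non-stabilised ylide with the aldehyde forms C6=C7; the aldehyde should be consumed at −78 °C far faster than the ketone, which is shielded by two ortho silyloxy groups, can be attacked or enolised.

Step 21
Reactants: 31 (6Z,9R,10E,12Z,15Z)-1-[2,6-bis(tert-butyldimethylsilyloxy)-4-methoxyphenyl]-9-(tert-butyldimethylsilyloxy)octadeca-6,10,12,15-tetraen-1-one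
Product: 32 (6Z,9R,10E,12Z,15Z)-1-(2,6-dihydroxy-4-methoxyphenyl)-9-hydroxyoctadeca-6,10,12,15-tetraen-1-one (CNP0541677.1)
Conditions: Bu4NF, AcOH, THF, 0 °C to rt
Reagents that add atoms: none
Why: Fluoride desilylation, buffered by acetic acid, removes the two aryl silyl ethers and the secondary allylic one under near-neutral conditions that the dienyl carbinol and the skipped triene should tolerate.

**Compound list**
1 | 5-methoxyresorcinol | COc1cc(O)cc(O)c1 | starting material
2 | 3-methoxy-5-(methoxymethoxy)phenol | COCOc1cc(O)cc(OC)c1 | intermediate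
3 | 3-methoxy-5-(methoxymethoxy)phenyl N-isopropylcarbamate | COCOc1cc(OC)cc(OC(=O)NC(C)C)c1 | intermediate
4 | 3-methoxy-5-(methoxymethoxy)phenyl N-(tert-butyldimethylsilyl)-N-isopropylcarbamate | COCOc1cc(OC)cc(OC(=O)N(C(C)C)[Si](C)(C)C(C)(C)C)c1 | intermediate
5 | 2-lithio-5-methoxy-3-(methoxymethoxy)phenyl N-(tert-butyldimethylsilyl)-N-isopropylcarbamate | COCOc1cc(OC)cc(OC(=O)N(C(C)C)[Si](C)(C)C(C)(C)C)c1[Li] | intermediate
6 | 5-methoxy-3-(methoxymethoxy)-2-(trimethylsilyl)phenyl N-(tert-butyldimethylsilyl)-N-isopropylcarbamate | COCOc1cc(OC)cc(OC(=O)N(C(C)C)[Si](C)(C)C(C)(C)C)c1[Si](C)(C)C | intermediate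
7 | 5-methoxy-3-(methoxymethoxy)-2-(trimethylsilyl)phenyl N-isopropylcarbamate | COCOc1cc(OC)cc(OC(=O)NC(C)C)c1[Si](C)(C)C | intermediate
8 | 5-methoxy-3-(methoxymethoxy)-2-(trimethylsilyl)phenol | COCOc1cc(OC)cc(O)c1[Si](C)(C)C | intermediate
9 | 5-methoxy-3-(methoxymethoxy)-2-(trimethylsilyl)phenyl trifluoromethanesulfonate | COc1cc(OCOC)c([Si](C)(C)C)c(OS(=O)(=O)C(F)(F)F)c1 | intermediate
10 | hept-6-enoic acid | C=CCCCCC(=O)O | starting material
11 | 5-methoxy-3-(methoxymethoxy)benzyne (1,2-didehydro) | COC1=CC#CC(OCOC)=C1 | intermediate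
12 | 1-[2-hydroxy-4-methoxy-6-(methoxymethoxy)phenyl]hept-6-en-1-one | C=CCCCCC(=O)c1c(O)cc(OC)cc1OCOC | intermediate
13 | 1-(2,6-dihydroxy-4-methoxyphenyl)hept-6-en-1-one | C=CCCCCC(=O)c1c(O)cc(OC)cc1O | intermediate
14 | 1-[2,6-bis(tert-butyldimethylsilyloxy)-4-methoxyphenyl]hept-6-en-1-one | C=CCCCCC(=O)c1c(O[Si](C)(C)C(C)(C)C)cc(OC)cc1O[Si](C)(C)C(C)(C)C | intermediate
15 | 6-[2,6-bis(tert-butyldimethylsilyloxy)-4-methoxyphenyl]-6-oxohexanal | O=CCCCCC(=O)c1c(O[Si](C)(C)C(C)(C)C)cc(OC)cc1O[Si](C)(C)C(C)(C)C | intermediate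
16 | (Z)-hex-3-en-1-ol | CC/C=C\CCO | starting material
17 | (Z)-1-iodohex-3-ene | CC/C=C\CCI | intermediate
18 | [(Z)-hex-3-enyl]triphenylphosphonium iodide | CC/C=C\CC[P+](c1ccccc1)(c1ccccc1)c1ccccc1.[I-] | intermediate
19 | (R)-α-hydroxy-γ-butyrolactone | O=C1OCC[C@H]1O | starting material
20 | (R)-3-(tert-butyldimethylsilyloxy)dihydrofuran-2(3H)-one | O=C1OCC[C@H]1O[Si](C)(C)C(C)(C)C | intermediate
21 | (R)-2-(tert-butyldimethylsilyloxy)-4-hydroxy-N-methoxy-N-methylbutanamide | CON(C)C(=O)[C@H](O[Si](C)(C)C(C)(C)C)CCO | intermediate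
22 | (R)-2,4-bis(tert-butyldimethylsilyloxy)-N-methoxy-N-methylbutanamide | CON(C)C(=O)[C@H](O[Si](C)(C)C(C)(C)C)CCO[Si](C)(C)C(C)(C)C | intermediate
23 | (R)-2,4-bis(tert-butyldimethylsilyloxy)butanal | O=C[C@H](O[Si](C)(C)C(C)(C)C)CCO[Si](C)(C)C(C)(C)C | intermediate
24 | (R,E)-4,6-bis(tert-butyldimethylsilyloxy)hex-2-enal | O=C/C=C/[C@H](O[Si](C)(C)C(C)(C)C)CCO[Si](C)(C)C(C)(C)C | intermediate
25 | [(Z)-hex-3-enylidene]triphenylphosphorane | CC/C=C\CC=P(c1ccccc1)(c1ccccc1)c1ccccc1 | intermediate
26 | (3R,4E,6Z,9Z)-1,3-bis(tert-butyldimethylsilyloxy)dodeca-4,6,9-triene | CC/C=C\C/C=C\C=C\[C@H](O[Si](C)(C)C(C)(C)C)CCO[Si](C)(C)C(C)(C)C | intermediate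
27 | (3R,4E,6Z,9Z)-3-(tert-butyldimethylsilyloxy)dodeca-4,6,9-trien-1-ol | CC/C=C\C/C=C\C=C\[C@H](O[Si](C)(C)C(C)(C)C)CCO | intermediate
28 | (3R,4E,6Z,9Z)-3-(tert-butyldimethylsilyloxy)-1-iodododeca-4,6,9-triene | CC/C=C\C/C=C\C=C\[C@H](O[Si](C)(C)C(C)(C)C)CCI | intermediate
29 | [(3R,4E,6Z,9Z)-3-(tert-butyldimethylsilyloxy)dodeca-4,6,9-trienyl]triphenylphosphonium iodide | CC/C=C\C/C=C\C=C\[C@H](O[Si](C)(C)C(C)(C)C)CC[P+](c1ccccc1)(c1ccccc1)c1ccccc1.[I-] | intermediate
30 | [(3R,4E,6Z,9Z)-3-(tert-butyldimethylsilyloxy)dodeca-4,6,9-trienylidene]triphenylphosphorane | CC/C=C\C/C=C\C=C\[C@H](O[Si](C)(C)C(C)(C)C)CC=P(c1ccccc1)(c1ccccc1)c1ccccc1 | intermediate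
31 | (6Z,9R,10E,12Z,15Z)-1-[2,6-bis(tert-butyldimethylsilyloxy)-4-methoxyphenyl]-9-(tert-butyldimethylsilyloxy)octadeca-6,10,12,15-tetraen-1-one | CC/C=C\C/C=C\C=C\[C@H](O[Si](C)(C)C(C)(C)C)C/C=C\CCCCC(=O)c1c(O[Si](C)(C)C(C)(C)C)cc(OC)cc1O[Si](C)(C)C(C)(C)C | intermediate
32 | (6Z,9R,10E,12Z,15Z)-1-(2,6-dihydroxy-4-methoxyphenyl)-9-hydroxyoctadeca-6,10,12,15-tetraen-1-one | CC/C=C\C/C=C\C=C\[C@H](O)C/C=C\CCCCC(=O)c1c(O)cc(OC)cc1O | target

**Step count and risks**

Total step count: 21. Longest linear sequence: 11 steps (steps 11–19, then 20 and 21, from lactone 19); the aryl arm is 10 steps (steps 1–8, 20, 21).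

Steps most likely to fail:

1. Step 5 (aryne insertion). The ortho-(acyloxy)aryl anion may be protonated by the bifluoride formed from the acid before it transfers the acyl group, so that the reaction stops at the aryl ester. The product phenoxide may also be arylated by a second aryne. Fallback, setting out from 1 and 10 and coming back at 13: excess MOMCl/i-Pr2NEt converts 1 into 1-methoxy-3,5-bis(methoxymethoxy)benzene F1. Carbonyldiimidazole, then MeNH(OMe)·HCl, converts 10 into N-methoxy-N-methylhept-6-enamide F2. n-BuLi (THF, 0 °C) metalates F1 between its two MOM-oxy groups to 2-lithio-5-methoxy-1,3-bis(methoxymethoxy)benzene F3, which is not isolated and is acylated by F2 (Weinreb ketone synthesis) to 1-[4-methoxy-2,6-bis(methoxymethoxy)phenyl]hept-6-en-1-one F4. HCl in MeOH removes both MOM groups of F4 and gives 13.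

2. Step 20 (Wittig union). The basic ylide may deprotonate the 1,6-keto aldehyde (enolisation, intramolecular aldol between C2 and C6) instead of adding to it, and Z-selectivity may erode. Fallback, setting out from 9 and 27 and coming back at 31, a B-alkyl Suzuki–Miyaura union that forms C5–C6 without a basic ylide meeting the keto aldehyde: pent-4-enoic acid (C=CCCC(=O)O, bought) replaces 10 under the conditions of step 5 and gives, through aryne 11, 1-[2-hydroxy-4-methoxy-6-(methoxymethoxy)phenyl]pent-4-en-1-one F5. The conditions of steps 6 and 7 convert it into 1-(2,6-dihydroxy-4-methoxyphenyl)pent-4-en-1-one F6 and then 1-[2,6-bis(tert-butyldimethylsilyloxy)-4-methoxyphenyl]pent-4-en-1-one F7. 9-BBN-H (THF, rt) hydroborates the terminal alkene of F7 to 5-(9-borabicyclo[3.3.1]nonan-9-yl)-1-[2,6-bis(tert-butyldimethylsilyloxy)-4-methoxyphenyl]pentan-1-one F8, which is not isolated. Alcohol 27 is oxidised (Dess–Martin periodinane, NaHCO3, CH2Cl2) to (3R,4E,6Z,9Z)-3-(tert-butyldimethylsilyloxy)dodeca-4,6,9-trienal F9. Stork–Zhao olefination (Ph3PCH2I iodide, NaN(SiMe3)2, THF, −78 °C) converts F9 into (1Z,4R,5E,7Z,10Z)-4-(tert-butyldimethylsilyloxy)-1-iodotrideca-1,5,7,10-tetraene F10. Coupling of F8 with F10 (PdCl2(dppf), AsPh3, K3PO4, DMF/H2O, rt) proceeds with retention of the Z geometry and gives 31. Any aryl silyl ether lost to the aqueous base is of no consequence, since step 21 removes all three.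

3. Step 3 (site of ortho-metalation). Lithiation may take place in part at the carbon between the carbamate and the methoxy group, which would lead to the wrong silane and hence the wrong aryne, or the aryllithium may undergo a carbamoyl shift before it is silylated. Fallback, setting out from 1 and coming back at 9, in which the silyl group is placed while the ring is still symmetrical: ClC(O)NEt2/K2CO3 (MeCN, reflux) converts 1 into 5-methoxy-1,3-phenylene bis(N,N-diethylcarbamate) F11. s-BuLi/TMEDA (THF, −78 °C) metalates F11 between the two carbamates to the 2-lithio compound F12, which is not isolated and is trapped by TMSCl as 5-methoxy-2-(trimethylsilyl)-1,3-phenylene bis(N,N-diethylcarbamate) F13. LiAlH4 (THF, neutral work-up) cleaves both carbamates to 5-methoxy-2-(trimethylsilyl)benzene-1,3-diol F14. One equivalent of PhNTf2 with Et3N (CH2Cl2) gives, in a statistical desymmetrisation, 3-hydroxy-5-methoxy-2-(trimethylsilyl)phenyl trifluoromethanesulfonate F15. MOMCl/i-Pr2NEt converts F15 into 9.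

**Further compounds**
F1 | step 5 | 1-methoxy-3,5-bis(methoxymethoxy)benzene | COc1cc(OCOC)cc(OCOC)c1
F2 | step 5 | N-methoxy-N-methylhept-6-enamide | C=CCCCCC(=O)N(C)OC
F3 | step 5 | 2-lithio-5-methoxy-1,3-bis(methoxymethoxy)benzene | COc1cc(OCOC)c([Li])c(OCOC)c1
F4 | step 5 | 1-[4-methoxy-2,6-bis(methoxymethoxy)phenyl]hept-6-en-1-one | C=CCCCCC(=O)c1c(OCOC)cc(OC)cc1OCOC
F5 | step 20 | 1-[2-hydroxy-4-methoxy-6-(methoxymethoxy)phenyl]pent-4-en-1-one | C=CCCC(=O)c1c(O)cc(OC)cc1OCOC
F6 | step 20 | 1-(2,6-dihydroxy-4-methoxyphenyl)pent-4-en-1-one | C=CCCC(=O)c1c(O)cc(OC)cc1O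
F7 | step 20 | 1-[2,6-bis(tert-butyldimethylsilyloxy)-4-methoxyphenyl]pent-4-en-1-one | C=CCCC(=O)c1c(O[Si](C)(C)C(C)(C)C)cc(OC)cc1O[Si](C)(C)C(C)(C)C
F8 | step 20 | 5-(9-borabicyclo[3.3.1]nonan-9-yl)-1-[2,6-bis(tert-butyldimethylsilyloxy)-4-methoxyphenyl]pentan-1-one | O=C(CCCCB1C2CCCC1CCC2)c1c(O[Si](C)(C)C(C)(C)C)cc(OC)cc1O[Si](C)(C)C(C)(C)C
F9 | step 20 | (3R,4E,6Z,9Z)-3-(tert-butyldimethylsilyloxy)dodeca-4,6,9-trienal | CC/C=C\C/C=C\C=C\[C@H](O[Si](C)(C)C(C)(C)C)CC=O
F10 | step 20 | (1Z,4R,5E,7Z,10Z)-4-(tert-butyldimethylsilyloxy)-1-iodotrideca-1,5,7,10-tetraene | CC/C=C\C/C=C\C=C\[C@H](O[Si](C)(C)C(C)(C)C)C/C=C\I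
F11 | step 3 | 5-methoxy-1,3-phenylene bis(N,N-diethylcarbamate) | CCN(CC)C(=O)Oc1cc(OC)cc(OC(=O)N(CC)CC)c1
F12 | step 3 | 2-lithio-5-methoxy-1,3-phenylene bis(N,N-diethylcarbamate) | CCN(CC)C(=O)Oc1cc(OC)cc(OC(=O)N(CC)CC)c1[Li]
F13 | step 3 | 5-methoxy-2-(trimethylsilyl)-1,3-phenylene bis(N,N-diethylcarbamate) | CCN(CC)C(=O)Oc1cc(OC)cc(OC(=O)N(CC)CC)c1[Si](C)(C)C
F14 | step 3 | 5-methoxy-2-(trimethylsilyl)benzene-1,3-diol | COc1cc(O)c([Si](C)(C)C)c(O)c1
F15 | step 3 | 3-hydroxy-5-methoxy-2-(trimethylsilyl)phenyl trifluoromethanesulfonate | COc1cc(O)c([Si](C)(C)C)c(OS(=O)(=O)C(F)(F)F)c1
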